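**Plan**

1. Retrosynthetic cuts: (a) the furan C–O bond between chromone C2 and the ring D oxygen, back to a 2′-hydroxyisoflavone; (b) the chromone C3–aryl bond (Suzuki–Miyaura), giving a ring A/C iodochromone and a ring D boronate; (c) in ring D, the aryl–CH(O) bond and the CH(O)–CMe2 bond of the diol-bearing dihydropyran together, back to an aryl isopropenyl ether and a (Z)-1,2-bis(silyloxy)ethene.
2. Enabling feature: the pyran oxygen of ring D sits on an aromatic carbon whose only free ortho carbon lies between two oxygen-bearing ring carbons (the para carbon carries Br). Once protonated, the unit C(aryl)=C(aryl)–O–C(+)Me2 is a cationic 2-oxadiene whose two ends take up a two-carbon alkene.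
3. Forward, ring D: trioxygenated arene → isopropenyl ether → dihydropyran ring with both carbinol centres, delivered as silyl ethers (key step) → boronate. Ring A: phenol → acetophenone → 3-iodochromone → chromene ring by propargyl ether Claisen rearrangement.
4. Union and end game: Suzuki coupling, dehydrogenative closure of the furan ring, then removal of the allyl and silyl groups.
5. Stereochemistry: the carbinol carbon next to CMe2 (chroman C3, R) is set by the chiral counteranion in the key step; the benzylic carbinol carbon (chroman C4, S) is set by C3 in the trans ring closure; no later step touches either centre.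

Key step: step 7

Assumption: the sense of induction of the chiral acid in step 7 cannot be predicted with certainty; the catalyst antipode that leads to the (3R,4S) series is to be used, assigned by correlation with material from the fallback sequence for step 7.

**Route**

Step 1
Reactants: 1 2,5-dihydroxybenzaldehyde
Product: 2 2-hydroxy-5-[(triisopropylsilyl)oxy]benzaldehyde
Conditions: TIPSCl (1.05 equiv), imidazole, CH2Cl2/DMF, 0 °C
Reagents that add atoms: chlorotriisopropylsilane CC(C)[Si](Cl)(C(C)C)C(C)C
Why: The 5-OH is not hydrogen-bonded to the formyl group and is the more nucleophilic phenol, so one equivalent of the bulky silyl chloride should silylate it selectively (chemoselective O-silylation).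

Step 2
Reactants: 2 2-hydroxy-5-[(triisopropylsilyl)oxy]benzaldehyde
Product: 3 2-(allyloxy)-5-[(triisopropylsilyl)oxy]benzaldehyde
Conditions: allyl bromide, K2CO3, acetone, 50 °C
Reagents that add atoms: allyl bromide C=CCBr
Why: Williamson etherification of the remaining chelated phenol; an ether at this oxygen cannot migrate to the neighbouring phenol that step 3 sets free, and the aryl triisopropylsilyl ether should survive K2CO3 in acetone.

Step 3
Reactants: 3 2-(allyloxy)-5-[(triisopropylsilyl)oxy]benzaldehyde
Product: 5 2-(allyloxy)-5-[(triisopropylsilyl)oxy]phenol, via aryl formate 4 (not isolated)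
Conditions: mCPBA, CH2Cl2, 0 °C to rt; then Et3N (cat.), MeOH, 0 °C
Reagents that add atoms: 3-chloroperoxybenzoic acid OOC(=O)c1cccc(Cl)c1
Why: Dakin-type Baeyer–Villiger oxidation; the ortho-alkoxy aryl group should migrate faster than the deactivated allyl ether double bond is epoxidised, and the labile formate 4 is cleaved by methanolysis.

Step 4
Reactants: 5 2-(allyloxy)-5-[(triisopropylsilyl)oxy]phenol
Product: 6 2-(allyloxy)-4-bromo-5-[(triisopropylsilyl)oxy]phenol
Conditions: NBS, MeCN, −10 °C
Reagents that add atoms: N-bromosuccinimide O=C1CCC(=O)N1Br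
Why: Electrophilic aromatic bromination should go para to the free phenol; this blocks the most nucleophilic ring carbon before the cationic key step and provides the handle for the cross-coupling.

Step 5
Reactants: 6 2-(allyloxy)-4-bromo-5-[(triisopropylsilyl)oxy]phenol
Product: 7 1-(allyloxy)-5-bromo-2-(prop-1-en-2-yloxy)-4-[(triisopropylsilyl)oxy]benzene
Conditions: isopropenylboronic acid pinacol ester (2 equiv), Cu(OAc)2 (20 mol%), pyridine, 4 Å MS, CH2Cl2, O2 (1 atm), rt
Reagents that add atoms: isopropenylboronic acid pinacol ester CC(=C)B1OC(C)(C)C(C)(C)O1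
Why: Chan–Lam-type oxidative C–O coupling of a phenol with an alkenylboronate should give the aryl isopropenyl ether, the neutral precursor of the aryl oxocarbenium ion.

Step 6
Reactants: 8 (tert-butyldimethylsilyloxy)acetaldehyde
Product: 9 (Z)-1,2-bis[(tert-butyldimethylsilyl)oxy]ethene
Conditions: TBSOTf, Et3N, CH2Cl2, 0 °C
Reagents that add atoms: tert-butyldimethylsilyl trifluoromethanesulfonate CC(C)(C)[Si](C)(C)OS(=O)(=O)C(F)(F)F
Why: Soft enolisation of the α-silyloxy aldehyde with a silyl triflate and an amine (silyl enol ether formation) should give the enediol bis-silyl ether, the (Z) isomer being favoured for 1,2-dioxygenated alkenes.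

Step 7
Reactants: 7 1-(allyloxy)-5-bromo-2-(prop-1-en-2-yloxy)-4-[(triisopropylsilyl)oxy]benzene; 9 (Z)-1,2-bis[(tert-butyldimethylsilyl)oxy]ethene
Product: 10 (3R,4S)-8-(allyloxy)-6-bromo-3,4-bis[(tert-butyldimethylsilyl)oxy]-2,2-dimethyl-5-[(triisopropylsilyl)oxy]chromane
Conditions: chiral imidodiphosphorimidate Brønsted acid (IDPi, BINOL-derived, 3 mol%), 4 Å MS, toluene, −78 to −40 °C, slow addition of the enol ether to the acid and a slight excess of the enediol ether; Et3N quench
Reagents that add atoms: none
Why: Proposed new method: the confined chiral acid protonates the enol ether 7 to the aryl oxocarbenium ion ArO+=CMe2 (a cationic 2-oxadiene) paired with the chiral anion, the enediol silane 9 adds through carbon to the cationic carbon (Mukaiyama-type addition, bond CMe2–C3) and the silyl oxocarbenium ion so formed is attacked at once by the arene carbon that lies between the two oxygen-bearing ring carbons (Friedel–Crafts hydroxyalkylation, bond aryl–C4), loss of the arene proton returning the acid, so that one molecule of 7 and one of 9 combine in a net addition that keeps every atom of both. The closest known reaction types are the oxa-Povarov reaction (formal inverse-electron-demand [4+2] cycloaddition of aryl oxocarbenium ions with alkenes, run with SnCl4 and racemic) and the imidodiphosphorimidate-catalysed additions of silyl enolates to achiral iminium and oxocarbenium ions, in which the counteranion selects the face of the silyl nucleophile; new are the ketone-derived oxocarbenium ion, the 1,2-dioxygenated alkene and the enantioselective cascade. The dihydropyran ring closes in a 6-exo-trig attack of the arene on the C=O+ bond (endo with respect to the arene π bond). C3 is set by the chiral counteranion, which has to tell apart the two enantiotopic faces of the reacting carbon of the planar alkene 9 in the first, irreversible C–C bond formation (the cationic carbon carries two methyl groups and is not prochiral); C4 is set by C3 in the ring closure, where the two bulky silyloxy groups go anti (trans), and because the benzylic C4–O bond of this doubly oxygen-activated ring can ionise under the acid, the trans isomer is also expected from equilibration. Regioselectivity needs no control, since the other ortho position carries the allyloxy group and the para position bromine; chemoselectivity rests on the oxocarbenium ion reacting faster with the electron-rich silane 9 than with the allyl ether or a second molecule of 7, whose concentration the slow addition keeps low.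

Step 8
Reactants: 10 (3R,4S)-8-(allyloxy)-6-bromo-3,4-bis[(tert-butyldimethylsilyl)oxy]-2,2-dimethyl-5-[(triisopropylsilyl)oxy]chromane
Product: 11 (3R,4S)-8-(allyloxy)-3,4-bis[(tert-butyldimethylsilyl)oxy]-2,2-dimethyl-6-(4,4,5,5-tetramethyl-1,3,2-dioxaborolan-2-yl)-5-[(triisopropylsilyl)oxy]chromane
Conditions: B2pin2, Pd(dppf)Cl2 (5 mol%), KOAc, 1,4-dioxane, 85 °C
Reagents that add atoms: bis(pinacolato)diboron CC1(C)OB(OC1(C)C)B1OC(C)(C)C(C)(C)O1
Why: Miyaura borylation; zerovalent palladium should insert into the aryl–Br bond faster than it ionises the aryl allyl ether in the absence of a soft nucleophile, and the silyl ethers are inert.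

Step 9
Reactants: 12 2,6-dimethoxytoluene
Product: 14 3,5-dimethoxy-4-methylphenol, via arylboronic pinacol ester 13 (not isolated)
Conditions: B2pin2 (1.0 equiv), [Ir(OMe)(cod)]2 (1.5 mol%), 4,4′-di-tert-butyl-2,2′-bipyridine (3 mol%), THF, 80 °C; then H2O2 (30% aq.), NaOH, 0 °C
Reagents that add atoms: bis(pinacolato)diboron CC1(C)OB(OC1(C)C)B1OC(C)(C)C(C)(C)O1 (boryl group of 13); hydrogen peroxide OO (oxygen of 14)
Why: Sterically controlled Ir-catalysed C–H borylation should take the only C–H with no ortho substituent (para to the methyl group), and oxidation of the C–B bond gives the phenol in which the future pyranone oxygen is the only free OH.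

Step 10
Reactants: 14 3,5-dimethoxy-4-methylphenol
Product: 15 1-(6-hydroxy-2,4-dimethoxy-3-methylphenyl)ethan-1-one
Conditions: Ac2O, BF3·OEt2, 70 °C; aqueous work-up
Reagents that add atoms: acetic anhydride CC(=O)OC(C)=O
Why: Friedel–Crafts acetylation (via Fries-type acyl transfer) ortho to the phenol; the two free ring positions are equivalent, so only one acetophenone can form.

Step 11
Reactants: 15 1-(6-hydroxy-2,4-dimethoxy-3-methylphenyl)ethan-1-one
Product: 17 3-iodo-5,7-dimethoxy-6-methyl-4H-chromen-4-one, via enaminone 16 (not isolated)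
Conditions: Me2NCH(OMe)2, toluene, 95 °C; then I2, CHCl3, rt
Reagents that add atoms: N,N-dimethylformamide dimethyl acetal COC(OC)N(C)C; iodine II
Why: Enaminone formation and iodine-induced cyclisation (loss of dimethylamine, α-iodination) is the standard entry to 3-iodochromones; only one phenol is free, so the methyl group must end at C6 and not at C8.

Step 12
Reactants: 17 3-iodo-5,7-dimethoxy-6-methyl-4H-chromen-4-one
Product: 18 5,7-dihydroxy-3-iodo-6-methyl-4H-chromen-4-one
Conditions: BBr3 (4 equiv), CH2Cl2, −78 °C to rt; then H2O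
Reagents that add atoms: none
Why: Lewis acid ether cleavage of both aryl methyl ethers (the 5-OMe assisted by chelation to the carbonyl); the vinyl iodide and the pyranone should be inert to BBr3.

Step 13
Reactants: 18 5,7-dihydroxy-3-iodo-6-methyl-4H-chromen-4-one
Product: 19 5-hydroxy-3-iodo-6-methyl-7-[(2-methylbut-3-yn-2-yl)oxy]-4H-chromen-4-one
Conditions: 3-chloro-3-methylbut-1-yne, K2CO3, KI, CuI (cat.), acetone, 55 °C
Reagents that add atoms: 3-chloro-3-methylbut-1-yne C#CC(C)(C)Cl
Why: Copper-assisted O-propargylation should take place only at the 7-OH, because the 5-OH is tied up in a hydrogen bond to the carbonyl group.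

Step 14
Reactants: 19 5-hydroxy-3-iodo-6-methyl-7-[(2-methylbut-3-yn-2-yl)oxy]-4H-chromen-4-one
Product: 20 5-hydroxy-3-iodo-6,8,8-trimethyl-4H,8H-pyrano[2,3-f]chromen-4-one
Conditions: N,N-diethylaniline, 150 °C
Reagents that add atoms: none
Why: Aromatic propargyl Claisen rearrangement, 1,5-hydrogen shift and oxa-6π electrocyclisation give the 2,2-dimethylchromene; C6 carries the methyl group, so the rearrangement can only go to C8 (angular fusion).

Step 15
Reactants: 11 (3R,4S)-8-(allyloxy)-3,4-bis[(tert-butyldimethylsilyl)oxy]-2,2-dimethyl-6-(pinacolboryl)-5-[(triisopropylsilyl)oxy]chromane; 20 5-hydroxy-3-iodo-6,8,8-trimethyl-4H,8H-pyrano[2,3-f]chromen-4-one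
Product: 21 3-{(3R,4S)-8-(allyloxy)-3,4-bis[(tert-butyldimethylsilyl)oxy]-2,2-dimethyl-5-[(triisopropylsilyl)oxy]chroman-6-yl}-5-hydroxy-6,8,8-trimethyl-4H,8H-pyrano[2,3-f]chromen-4-one
Conditions: Pd(dppf)Cl2 (5 mol%), K3PO4, 1,4-dioxane/H2O (9:1), 70 °C
Reagents that add atoms: none
Why: Suzuki–Miyaura coupling of a 3-iodochromone with an arylboronate is the standard isoflavone construction; the chelated 5-OH, the chromene and the allyl and silyl ethers should be tolerated.

Step 16
Reactants: 21 the isoflavone of step 15
Product: 22 3-{(3R,4S)-8-(allyloxy)-3,4-bis[(tert-butyldimethylsilyl)oxy]-5-hydroxy-2,2-dimethylchroman-6-yl}-5-hydroxy-6,8,8-trimethyl-4H,8H-pyrano[2,3-f]chromen-4-one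
Conditions: Bu4NF/AcOH (1:1, 1.2 equiv), THF, 0 °C
Reagents that add atoms: none
Why: Fluoride cleaves the aryl silyl ether (phenoxide leaving group) far faster than the two hindered secondary alkyl TBS ethers; the benzylic oxygen stays silylated, so the free ortho-phenol has no leaving group from which a quinone methide could form.

Step 17
Reactants: 22 the 2′-hydroxyisoflavone of step 16
Product: 23 ring D O-allyl, bis-O-TBS ether of the target (allyl on the phenol of ring D, TBS on both carbinol oxygens, 5-OH of ring A free)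
Conditions: DDQ (1.2 equiv), anhydrous 1,4-dioxane, rt to 50 °C
Reagents that add atoms: none
Why: Dehydrogenative cyclisation of a 2′-hydroxyisoflavone to the coumaronochromone (conjugate addition of the phenol to chromone C2, then quinone dehydrogenation) has close precedent on pyrano-isoflavones; the two bulky trans silyloxy groups should hold the benzylic C4–H near the arene plane, which disfavours its abstraction.

Step 18
Reactants: 23 the O-allyl bis-O-TBS ether of the target
Product: 24 bis-O-TBS ether of the target (both carbinol oxygens silylated, all phenols free)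
Conditions: Pd(PPh3)4 (5 mol%), morpholine, THF, rt
Reagents that add atoms: none
Why: Tsuji–Trost deallylation; zerovalent palladium ionises the aryl allyl ether and morpholine traps the π-allyl complex under neutral conditions that should leave the chromene and the coumaronochromone untouched.

Step 19
Reactants: 24 the bis-O-TBS ether of the target
Product: 25 CNP0351839.1 (target; trans-diol, R at the carbinol carbon next to CMe2, S at the benzylic carbinol carbon)
Conditions: Bu4NF/AcOH (1:1, excess), THF, 45 °C
Reagents that add atoms: none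
Why: Buffered fluoride desilylation attacks silicon only, so both C–O bonds and with them both stereocentres are retained; acid, which could ionise the benzylic C–O bond, is avoided.

**Compound list**

1 | 2,5-dihydroxybenzaldehyde | O=Cc1cc(O)ccc1O | starting material
2 | 2-hydroxy-5-[(triisopropylsilyl)oxy]benzaldehyde | O=Cc1cc(O[Si](C(C)C)(C(C)C)C(C)C)ccc1O | intermediate
3 | 2-(allyloxy)-5-[(triisopropylsilyl)oxy]benzaldehyde | O=Cc1cc(O[Si](C(C)C)(C(C)C)C(C)C)ccc1OCC=C | intermediate
4 | 2-(allyloxy)-5-[(triisopropylsilyl)oxy]phenyl formate | O=COc1cc(O[Si](C(C)C)(C(C)C)C(C)C)ccc1OCC=C | intermediate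
5 | 2-(allyloxy)-5-[(triisopropylsilyl)oxy]phenol | Oc1cc(O[Si](C(C)C)(C(C)C)C(C)C)ccc1OCC=C | intermediate
6 | 2-(allyloxy)-4-bromo-5-[(triisopropylsilyl)oxy]phenol | Oc1cc(O[Si](C(C)C)(C(C)C)C(C)C)c(Br)cc1OCC=C | intermediate
7 | 1-(allyloxy)-5-bromo-2-(prop-1-en-2-yloxy)-4-[(triisopropylsilyl)oxy]benzene | C=C(C)Oc1cc(O[Si](C(C)C)(C(C)C)C(C)C)c(Br)cc1OCC=C | intermediate
8 | (tert-butyldimethylsilyloxy)acetaldehyde | CC(C)(C)[Si](C)(C)OCC=O | starting material
9 | (Z)-1,2-bis[(tert-butyldimethylsilyl)oxy]ethene | CC(C)(C)[Si](C)(C)O/C=C\O[Si](C)(C)C(C)(C)C | intermediate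
10 | (3R,4S)-8-(allyloxy)-6-bromo-3,4-bis[(tert-butyldimethylsilyl)oxy]-2,2-dimethyl-5-[(triisopropylsilyl)oxy]chromane | CC1(C)Oc2c(OCC=C)cc(Br)c(O[Si](C(C)C)(C(C)C)C(C)C)c2[C@H](O[Si](C)(C)C(C)(C)C)[C@H]1O[Si](C)(C)C(C)(C)C | intermediate
11 | (3R,4S)-8-(allyloxy)-3,4-bis[(tert-butyldimethylsilyl)oxy]-2,2-dimethyl-6-(4,4,5,5-tetramethyl-1,3,2-dioxaborolan-2-yl)-5-[(triisopropylsilyl)oxy]chromane | CC1(C)Oc2c(OCC=C)cc(B3OC(C)(C)C(C)(C)O3)c(O[Si](C(C)C)(C(C)C)C(C)C)c2[C@H](O[Si](C)(C)C(C)(C)C)[C@H]1O[Si](C)(C)C(C)(C)C | intermediate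
12 | 2,6-dimethoxytoluene (1,3-dimethoxy-2-methylbenzene) | COc1cccc(OC)c1C | starting material
13 | 2-(3,5-dimethoxy-4-methylphenyl)-4,4,5,5-tetramethyl-1,3,2-dioxaborolane | COc1cc(cc(OC)c1C)B1OC(C)(C)C(C)(C)O1 | intermediate
14 | 3,5-dimethoxy-4-methylphenol | COc1cc(O)cc(OC)c1C | intermediate
15 | 1-(6-hydroxy-2,4-dimethoxy-3-methylphenyl)ethan-1-one | CC(=O)c1c(O)cc(OC)c(C)c1OC | intermediate
16 | (E)-3-(dimethylamino)-1-(6-hydroxy-2,4-dimethoxy-3-methylphenyl)prop-2-en-1-one | CN(C)/C=C/C(=O)c1c(O)cc(OC)c(C)c1OC | intermediate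
17 | 3-iodo-5,7-dimethoxy-6-methyl-4H-chromen-4-one | COc1cc2occ(I)c(=O)c2c(OC)c1C | intermediate
18 | 5,7-dihydroxy-3-iodo-6-methyl-4H-chromen-4-one | Cc1c(O)cc2occ(I)c(=O)c2c1O | intermediate
19 | 5-hydroxy-3-iodo-6-methyl-7-[(2-methylbut-3-yn-2-yl)oxy]-4H-chromen-4-one | Cc1c(OC(C)(C)C#C)cc2occ(I)c(=O)c2c1O | intermediate
20 | 5-hydroxy-3-iodo-6,8,8-trimethyl-4H,8H-pyrano[2,3-f]chromen-4-one | Cc1c2c(c3occ(I)c(=O)c3c1O)C=CC(C)(C)O2 | intermediate
21 | 3-{(3R,4S)-8-(allyloxy)-3,4-bis[(tert-butyldimethylsilyl)oxy]-2,2-dimethyl-5-[(triisopropylsilyl)oxy]chroman-6-yl}-5-hydroxy-6,8,8-trimethyl-4H,8H-pyrano[2,3-f]chromen-4-one | Cc1c2c(c3occ(-c4cc(OCC=C)c5OC(C)(C)[C@H](O[Si](C)(C)C(C)(C)C)[C@@H](O[Si](C)(C)C(C)(C)C)c5c4O[Si](C(C)C)(C(C)C)C(C)C)c(=O)c3c1O)C=CC(C)(C)O2 | intermediate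
22 | 3-{(3R,4S)-8-(allyloxy)-3,4-bis[(tert-butyldimethylsilyl)oxy]-5-hydroxy-2,2-dimethylchroman-6-yl}-5-hydroxy-6,8,8-trimethyl-4H,8H-pyrano[2,3-f]chromen-4-one | Cc1c2c(c3occ(-c4cc(OCC=C)c5OC(C)(C)[C@H](O[Si](C)(C)C(C)(C)C)[C@@H](O[Si](C)(C)C(C)(C)C)c5c4O)c(=O)c3c1O)C=CC(C)(C)O2 | intermediate
23 | ring D O-allyl, bis-O-TBS ether of the target (hexacyclic pyrano-coumaronochromone; trans carbinol centres R next to CMe2 and S benzylic) | Cc1c2c(c3oc4oc5c6c(c(OCC=C)cc5c4c(=O)c3c1O)OC(C)(C)[C@H](O[Si](C)(C)C(C)(C)C)[C@H]6O[Si](C)(C)C(C)(C)C)C=CC(C)(C)O2 | intermediate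
24 | bis-O-TBS ether of the target (both carbinol oxygens silylated, phenols free) | Cc1c2c(c3oc4oc5c6c(c(O)cc5c4c(=O)c3c1O)OC(C)(C)[C@H](O[Si](C)(C)C(C)(C)C)[C@H]6O[Si](C)(C)C(C)(C)C)C=CC(C)(C)O2 | intermediate
25 | CNP0351839.1 | Cc1c2c(c3oc4oc5c6c(c(O)cc5c4c(=O)c3c1O)OC(C)(C)[C@H](O)[C@H]6O)C=CC(C)(C)O2 | target

**Step count and risks**

Total step count: 19. Longest linear sequence: 12 steps (steps 1–5, 7, 8 and 15–19).

Steps most likely to fail:

Step 7 (proposed new method). The likely failures are poor discrimination of the two enantiotopic faces of the reacting alkene carbon by the counteranion, loss of the trans relationship through ionisation at the benzylic carbon, and protonation of the silane 9 in place of 7 with oligomerisation. The fallback uses known chemistry, sets out from 6 and comes back at 10. O-Alkylation of 6 with 3-chloro-3-methylbut-1-yne (CuCl2 cat., DBU, MeCN, 0 °C) would give 1-(allyloxy)-5-bromo-2-[(2-methylbut-3-yn-2-yl)oxy]-4-[(triisopropylsilyl)oxy]benzene F1. Heating in xylene at 130 °C, below the temperature at which the allyl ether rearranges, should bring about the propargyl Claisen rearrangement, 1,5-hydrogen shift and oxa-6π electrocyclisation onto the same free ortho carbon and give 8-(allyloxy)-6-bromo-2,2-dimethyl-5-[(triisopropylsilyl)oxy]-2H-chromene F2. Jacobsen epoxidation with (R,R)-N,N′-bis(3,5-di-tert-butylsalicylidene)-1,2-cyclohexanediaminomanganese chloride (trivalent manganese), NaOCl and 4-phenylpyridine N-oxide should give (3R,4R)-8-(allyloxy)-6-bromo-3,4-epoxy-2,2-dimethyl-5-[(triisopropylsilyl)oxy]chromane F3; the terminal allyl double bond is a poor substrate for this catalyst. Acid-catalysed hydrolysis (H2SO4 cat., THF/H2O, 0 °C) with inversion at the benzylic carbon should give (3R,4S)-8-(allyloxy)-6-bromo-2,2-dimethyl-5-[(triisopropylsilyl)oxy]chromane-3,4-diol F4, and silylation with TBSOTf and 2,6-lutidine returns to 10.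

Step 17. The likely failures are over-oxidation of the electron-rich ring D (a hydroquinone monoether once the 2′-phenol is free) and hydride abstraction at the benzylic C4–H in place of C–O ring closure. The fallback avoids any quinone oxidant, sets out from 22 and comes back at 23. Nucleophilic (Weitz–Scheffer) epoxidation of the chromone C2=C3 bond with t-BuOOH and DBU in CH2Cl2 leaves the electron-rich chromene double bond alone and would give the 2,3-epoxyisoflavanone F5. The neighbouring 2′-phenoxide should open it at C2 (5-exo-tet) to the cis-fused 3-hydroxy-2,3-dihydrocoumaronochromone F6. Syn-dehydration of this tertiary alcohol with the Burgess reagent restores the C2=C3 bond and gives 23.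

Step 5. The likely failures are oxidative degradation of the electron-rich phenol under Cu/O2 and slow transmetalation of the 1,1-disubstituted alkenylboronate. The fallback uses no oxidant, sets out from 6 and comes back at 7. Acetylation (Ac2O, pyridine) would give 2-(allyloxy)-4-bromo-5-[(triisopropylsilyl)oxy]phenyl acetate F7, and methylenation of the ester carbonyl with Cp2TiMe2 (toluene, 65 °C; Petasis variant of the Tebbe olefination) gives 7.

**Further compounds**

F1 | step 7 | 1-(allyloxy)-5-bromo-2-[(2-methylbut-3-yn-2-yl)oxy]-4-[(triisopropylsilyl)oxy]benzene | C#CC(C)(C)Oc1cc(O[Si](C(C)C)(C(C)C)C(C)C)c(Br)cc1OCC=C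
F2 | step 7 | 8-(allyloxy)-6-bromo-2,2-dimethyl-5-[(triisopropylsilyl)oxy]-2H-chromene | CC1(C)C=Cc2c(O[Si](C(C)C)(C(C)C)C(C)C)c(Br)cc(OCC=C)c2O1
F3 | step 7 | (3R,4R)-8-(allyloxy)-6-bromo-3,4-epoxy-2,2-dimethyl-5-[(triisopropylsilyl)oxy]chromane | CC1(C)Oc2c(OCC=C)cc(Br)c(O[Si](C(C)C)(C(C)C)C(C)C)c2[C@H]3O[C@H]31
F4 | step 7 | (3R,4S)-8-(allyloxy)-6-bromo-2,2-dimethyl-5-[(triisopropylsilyl)oxy]chromane-3,4-diol | CC1(C)Oc2c(OCC=C)cc(Br)c(O[Si](C(C)C)(C(C)C)C(C)C)c2[C@H](O)[C@H]1O
F5 | step 17 | 2,3-epoxide of isoflavone 22 (2,3-epoxyisoflavanone, mixture at the two new centres) | Cc1c2c(c3OC4OC4(c5cc(OCC=C)c6OC(C)(C)[C@H](O[Si](C)(C)C(C)(C)C)[C@@H](O[Si](C)(C)C(C)(C)C)c6c5O)C(=O)c3c1O)C=CC(C)(C)O2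
F6 | step 17 | cis-fused 3-hydroxy-2,3-dihydro derivative of 23 (OH on the former chromone C3, H on C2, mixture at the two new centres) | Cc1c2c(c3OC4Oc5c6c(c(OCC=C)cc5C4(O)C(=O)c3c1O)OC(C)(C)[C@H](O[Si](C)(C)C(C)(C)C)[C@H]6O[Si](C)(C)C(C)(C)C)C=CC(C)(C)O2
F7 | step 5 | 2-(allyloxy)-4-bromo-5-[(triisopropylsilyl)oxy]phenyl acetate | CC(=O)Oc1cc(O[Si](C(C)C)(C(C)C)C(C)C)c(Br)cc1OCC=C
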